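**Assumption:** the target has no stereocentre and no E/Z alkene, so it is achiral and needs no enantiocontrol. The stereocentres in the intermediates are racemic and are erased in the last step.

## Retrosynthetic overview
1. The flavonol is the enol of a 2-arylchromane-3,4-dione. Its C3 carbonyl is traced back to a C–NO2 carbon (oxidative Nef-type exchange), which gives a 2-aryl-3-nitro-2H-chromene.
2. Key disconnection is C3–C4. C3 acts as a masked acyl anion (α-nitro carbanion, d1) and attacks the A-ring formyl carbon C4. Both are carbonyl carbons in the dione, so both are normally electrophilic.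
3. The carbanion forms in situ by oxa-Michael addition (O1–C2 bond) of an ortho-OH of the A-ring aldehyde to 4-hydroxy-β-nitrostyrene.
4. Both prenyl groups are installed first, on phloroglucinaldehyde. The symmetric product has two equivalent ortho-OH groups, so only one regioisomer can form.
5. Rings A and B are bought. Only ring C (the pyranone) is built, in the domino step, and it is aromatised in the last step.

## Route

Step 1
Reactants: 1 2,4,6-trihydroxybenzaldehyde; 2 prenyl bromide (2.1 equiv)
Product: 3 2,4,6-trihydroxy-3,5-bis(3-methylbut-2-en-1-yl)benzaldehyde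
Conditions: KOH (2.1 equiv), MeOH/H2O, 0 °C → rt
Reagents that add atoms: prenyl bromide (compound 2), CC(C)=CCBr
Why: Phenolate C-alkylation (SN2 at the primary allylic bromide) of an acylphloroglucinol, in which the hydrogen-bonded phenolate in protic medium reacts at its two free ring carbons rather than at oxygen (the classical deoxyhumulone-type diprenylation), the formyl group has no α-H and survives as a vinylogous carboxylate, and no stereocentre is formed.

Step 2
Reactants: 3 2,4,6-trihydroxy-3,5-bis(3-methylbut-2-en-1-yl)benzaldehyde; 4 (E)-4-(2-nitrovinyl)phenol (1.3 equiv)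
Product: 7 rac-2-(4-hydroxyphenyl)-3-nitro-6,8-bis(3-methylbut-2-en-1-yl)-2H-chromene-5,7-diol, via oxa-Michael adduct 5 (not isolated), via nitrochromanol 6 (not isolated)
Conditions: DABCO (0.5 equiv), 4 Å MS, THF, 60 °C, N2
Reagents that add atoms: none
Why: Domino oxa-Michael/intramolecular Henry (nitroaldol)/E1cB dehydration, known for salicylaldehydes and β-nitrostyrenes, in which either equivalent ortho-phenoxide adds to 4 to give 5 and unmasks C3 as an α-nitro carbanion (a masked acyl anion of the later C3 carbonyl), this carbanion attacks the formyl carbon C4 to give 6, irreversible water loss to the push–pull chromene 7 drives the reversible steps (including unproductive addition of the para-OH), and the new C2 stereocentre is racemic and removed in step 3.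

Step 3
Reactants: 7 rac-2-(4-hydroxyphenyl)-3-nitro-6,8-bis(3-methylbut-2-en-1-yl)-2H-chromene-5,7-diol
Product: 11 6,8-diprenylkaempferol, via nitro epoxide 8 (not isolated), via 4-hydroperoxy ketone 9 (not isolated), via chromane-3,4-dione 10 (not isolated)
Conditions: 30% H2O2 (3 equiv), NaOH (5 equiv), MeOH/THF, 0 °C → rt; pH 6 phosphate work-up
Reagents that add atoms: hydrogen peroxide, OO
Why: Weitz–Scheffer nucleophilic epoxidation followed by an oxidative Nef-type exchange (the known alkaline-peroxide conversion of 2-aryl-3-nitro-2H-chromenes into flavonols), in which HOO⁻ adds at C4 and closes to 8, a second HOO⁻ opens 8 at benzylic C4 and expels nitrite to give 9, Kornblum–DeLaMare fragmentation gives 10, enolisation to the aromatic pyranone 11 erases C2, and the unactivated prenyl alkenes are inert to the nucleophilic oxidant (the pH 6 work-up keeps nitrite from forming HNO2).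

## Compound list
1 | 2,4,6-trihydroxybenzaldehyde | O=Cc1c(O)cc(O)cc1O | starting material
2 | prenyl bromide (1-bromo-3-methylbut-2-ene) | CC(C)=CCBr | starting material
3 | 2,4,6-trihydroxy-3,5-bis(3-methylbut-2-en-1-yl)benzaldehyde | O=Cc1c(O)c(CC=C(C)C)c(O)c(CC=C(C)C)c1O | intermediate
4 | (E)-4-(2-nitrovinyl)phenol (trans-4-hydroxy-β-nitrostyrene) | O=[N+]([O-])/C=C/c1ccc(O)cc1 | starting material
5 | 2,4-dihydroxy-6-[1-(4-hydroxyphenyl)-2-nitroethoxy]-3,5-diprenylbenzaldehyde (racemic, not isolated) | O=Cc1c(O)c(CC=C(C)C)c(O)c(CC=C(C)C)c1OC(C[N+](=O)[O-])c1ccc(O)cc1 | intermediate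
6 | 2-(4-hydroxyphenyl)-3-nitro-6,8-diprenylchromane-4,5,7-triol (racemic diastereomer mixture, not isolated) | OC1c2c(O)c(CC=C(C)C)c(O)c(CC=C(C)C)c2OC(c2ccc(O)cc2)C1[N+](=O)[O-] | intermediate
7 | rac-2-(4-hydroxyphenyl)-3-nitro-6,8-diprenyl-2H-chromene-5,7-diol | O=[N+]([O-])C1=Cc2c(O)c(CC=C(C)C)c(O)c(CC=C(C)C)c2OC1c1ccc(O)cc1 | intermediate
8 | 3,4-epoxy-2-(4-hydroxyphenyl)-3-nitro-6,8-diprenylchromane-5,7-diol (racemic, not isolated) | O=[N+]([O-])C12OC1c1c(O)c(CC=C(C)C)c(O)c(CC=C(C)C)c1OC2c1ccc(O)cc1 | intermediate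
9 | 4-hydroperoxy-5,7-dihydroxy-2-(4-hydroxyphenyl)-6,8-diprenylchroman-3-one (racemic, not isolated) | OOC1c2c(O)c(CC=C(C)C)c(O)c(CC=C(C)C)c2OC(c2ccc(O)cc2)C1=O | intermediate
10 | 5,7-dihydroxy-2-(4-hydroxyphenyl)-6,8-diprenylchromane-3,4-dione (racemic, not isolated) | O=C1C(=O)c2c(O)c(CC=C(C)C)c(O)c(CC=C(C)C)c2OC1c1ccc(O)cc1 | intermediate
11 | 6,8-diprenylkaempferol (achiral) | CC(C)=CCc1c(O)c(CC=C(C)C)c2oc(-c3ccc(O)cc3)c(O)c(=O)c2c1O | target

## Step count and risks
Total steps: 3. Longest linear sequence: 3 (1 → 3 → 7 → 11).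

**Step 2 (highest risk).** The formyl group of 3 is a deactivated vinylogous acid. Both partners also carry acidic phenols, so the Henry closure may be slow and 4 may oligomerise.

The fallback sets out from 3 and comes back at 7. It first turns C4 into a much stronger electrophile. Compound 3 is condensed with p-toluenesulfonamide (cat. pyrrolidine, 4 Å MS, CH2Cl2, 40 °C) to give the N-tosyl aldimine of 3, F2. F2 then reacts with 4 (DABCO, THF, rt) in an oxa-Michael/aza-Henry domino to give 4-(tosylamino)-3-nitrochromane F3. On warming with the base, F3 loses the sulfonamide by E1cB and gives 7.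

**Step 3.** In alkali, 7 is a phenolate-conjugated (vinylogous) nitronate, which may resist HOO⁻ addition. The free polyphenolic flavonol may also be over-oxidised.

The fallback sets out from 7 and comes back at 11. It oxidises a neutral, fully capped nitroalkene instead. MOMCl and i-Pr2NEt in CH2Cl2 give the tris(methoxymethyl) ether of 7, F4. H2O2/NaOH in MeOH/THF then gives 5,7,4'-tri-O-methoxymethyl-6,8-diprenylkaempferol F5. Treatment with 3 M HCl/MeOH at 45 °C, conditions that ortho-prenylphenols tolerate, releases 11.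

**Step 1.** Mono-alkylation, O-alkylation and geminal (dearomatised) alkylation all compete, so only a moderate yield is expected.

The fallback sets out from 1 (with 2) and comes back at 3. It separates alkylation from C–C bond formation. Clean O-alkylation in aprotic medium (K2CO3, acetone, reflux) gives 2-hydroxy-4,6-bis(3-methylbut-2-en-1-yloxy)benzaldehyde F1. Montmorillonite K10 (CH2Cl2, 0 °C) then promotes the [1,3] O→C prenyl shift of both ethers to the free ortho carbons and gives 3.

## Further compounds
F1 | step 1 | 2-hydroxy-4,6-bis(3-methylbut-2-en-1-yloxy)benzaldehyde | O=Cc1c(O)cc(OCC=C(C)C)cc1OCC=C(C)C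
F2 | step 2 | (E)-N-[2,4,6-trihydroxy-3,5-diprenylbenzylidene]-4-methylbenzenesulfonamide | Cc1ccc(cc1)S(=O)(=O)/N=C/c1c(O)c(CC=C(C)C)c(O)c(CC=C(C)C)c1O
F3 | step 2 | N-[5,7-dihydroxy-2-(4-hydroxyphenyl)-3-nitro-6,8-diprenylchroman-4-yl]-4-methylbenzenesulfonamide (racemic diastereomer mixture) | Cc1ccc(cc1)S(=O)(=O)NC1c2c(O)c(CC=C(C)C)c(O)c(CC=C(C)C)c2OC(c2ccc(O)cc2)C1[N+](=O)[O-]
F4 | step 3 | rac-5,7-bis(methoxymethoxy)-2-[4-(methoxymethoxy)phenyl]-3-nitro-6,8-diprenyl-2H-chromene | O=[N+]([O-])C1=Cc2c(OCOC)c(CC=C(C)C)c(OCOC)c(CC=C(C)C)c2OC1c1ccc(OCOC)cc1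
F5 | step 3 | 3-hydroxy-5,7-bis(methoxymethoxy)-2-[4-(methoxymethoxy)phenyl]-6,8-diprenyl-4H-chromen-4-one | COCOc1ccc(cc1)-c1oc2c(CC=C(C)C)c(OCOC)c(CC=C(C)C)c(OCOC)c2c(=O)c1O
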